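Rings B and C each carry in sequence C1' (bridge), C2'–OH, C3'–acetyl, C4'–OMe, C5'–methyl, C6'–OH, the pattern of a 3-acyl-4-methoxy-5-methyl-2-pyrone whose lactone carbonyl C2 becomes C2', whose ring oxygen stays on C6 as the C6' phenol and whose lateral CH2 becomes C1'. Two such pyrones, acetyl masked as enol ether, hang on tribenzyl-protected ring A through CH2CH2 links. Methoxide and then a strong base open both lactones and close both arenes by Claisen condensation in one operation, making both C1'–C2' bonds. Hydrogenolysis and a single Friedel–Crafts acylation with the (R)-acyl chloride at the only free carbon of ring A complete the target.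

Key step: step 10

Remark: with the ring B and ring C numbering used above the new bond is C1'–C2' (C1'–C6' already exists as the pyrone C6–CH2 bond); the acetyl groups pass through the key step as 1-ethoxyvinyl ethers because a free acetyl opens a competing aldol closure, C3 is brominated before the pyrone meets ring A because the free C–H of ring A would be halogenated first, and the arms are joined to a stable dialdehyde in place of a labile 2,4,6-trialkoxybenzyl bromide.

Step 1
Reactants: 1 3-methylpentane-2,4-dione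
Product: 2 4-methyl-3,5-dioxohexanoic acid
Conditions: LiN(iPr)2 (2.2 equiv), THF, −78 → 0 °C; CO2, −78 °C; 2 M HCl, 0 °C; crude acid used at once
Reagents that add atoms: carbon dioxide, O=C=O
Why: Carboxylation of a β-diketone 1,3-dianion, which reacts with CO2 at the more basic terminal carbanion; C4 of 2 is enolised and carries no stereochemical information.

Step 2
Reactants: 2 4-methyl-3,5-dioxohexanoic acid
Product: 3 4-hydroxy-5,6-dimethyl-2H-pyran-2-one
Conditions: 1,1'-carbonyldiimidazole, THF, rt; then 1 M HCl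
Reagents that add atoms: none
Why: Cyclodehydration of a 3,5-dioxo acid: the acyl imidazolide is captured by the enol oxygen of the 5-ketone to give the 4-hydroxy-2-pyrone.

Step 3
Reactants: 3 4-hydroxy-5,6-dimethyl-2H-pyran-2-one
Product: 4 4-methoxy-5,6-dimethyl-2H-pyran-2-one
Conditions: Me2SO4, K2CO3, acetone, reflux
Reagents that add atoms: dimethyl sulfate, COS(=O)(=O)OC
Why: Williamson-type O-methylation of the vinylogous acid, which under these conditions should favour the 4-methoxy-2-pyrone over the 2-methoxy-4-pyrone.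

Step 4
Reactants: 4 4-methoxy-5,6-dimethyl-2H-pyran-2-one
Product: 5 3-bromo-4-methoxy-5,6-dimethyl-2H-pyran-2-one
Conditions: N-bromosuccinimide, MeCN, rt, dark
Reagents that add atoms: N-bromosuccinimide, O=C1CCC(=O)N1Br
Why: Electrophilic bromination at C3, the only unsubstituted ring carbon and the β-carbon of the enol ether; polar solvent and darkness suppress radical bromination of the methyl groups.

Step 5
Reactants: 6 phloroglucinol
Product: 7 2,4,6-trihydroxybenzene-1,3-dicarbaldehyde
Conditions: POCl3 (2.5 equiv), DMF (2.5 equiv), 1,4-dioxane, rt; then H2O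
Reagents that add atoms: N,N-dimethylformamide, CN(C)C=O; water, O
Why: Twofold Vilsmeier–Haack formylation, each formyl group deactivating the ring so that the stoichiometry should hold the reaction at the dialdehyde.

Step 6
Reactants: 7 2,4,6-trihydroxybenzene-1,3-dicarbaldehyde
Product: 8 2,4,6-tris(benzyloxy)benzene-1,3-dicarbaldehyde
Conditions: BnBr, K2CO3, DMF, 50 °C
Reagents that add atoms: benzyl bromide, BrCc1ccccc1
Why: Williamson ether synthesis; the two formyl groups lower the carbon nucleophilicity of the phenoxide, so O-benzylation should prevail over C-benzylation.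

Step 7
Reactants: 5 3-bromo-4-methoxy-5,6-dimethyl-2H-pyran-2-one; 8 2,4,6-tris(benzyloxy)benzene-1,3-dicarbaldehyde
Product: 9 6,6'-{[2,4,6-tris(benzyloxy)-1,3-phenylene]bis(2-hydroxyethane-2,1-diyl)}bis(3-bromo-4-methoxy-5-methyl-2H-pyran-2-one), mixture of diastereomers
Conditions: 5 (2.3 equiv), LiN(SiMe3)2, THF, −78 °C; then 8, −78 °C; AcOH, −78 °C
Reagents that add atoms: none
Why: Vinylogous aldol addition: the 6-methyl group alone is conjugated to the lactone carbonyl, so its trienolate adds through the terminal carbon to both aldehydes; the two carbinol centres form without control and are removed in step 8.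

Step 8
Reactants: 9 6,6'-{[2,4,6-tris(benzyloxy)-1,3-phenylene]bis(2-hydroxyethane-2,1-diyl)}bis(3-bromo-4-methoxy-5-methyl-2H-pyran-2-one)
Product: 10 6,6'-{[2,4,6-tris(benzyloxy)-1,3-phenylene]bis(ethane-2,1-diyl)}bis(3-bromo-4-methoxy-5-methyl-2H-pyran-2-one)
Conditions: Et3SiH, CF3CO2H, CH2Cl2, −20 → 0 °C
Reagents that add atoms: none
Why: Ionic hydrogenation: the acid ionises each 2,4,6-tris(benzyloxy)benzylic alcohol to a strongly stabilised cation that the silane reduces, and any styrene formed by proton loss re-enters through the same cation.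

Step 9
Reactants: 10 6,6'-{[2,4,6-tris(benzyloxy)-1,3-phenylene]bis(ethane-2,1-diyl)}bis(3-bromo-4-methoxy-5-methyl-2H-pyran-2-one)
Product: 11 6,6'-{[2,4,6-tris(benzyloxy)-1,3-phenylene]bis(ethane-2,1-diyl)}bis[3-(1-ethoxyethenyl)-4-methoxy-5-methyl-2H-pyran-2-one]
Conditions: CH2=C(OEt)SnBu3 (2.6 equiv), PdCl2(PPh3)2, toluene, 100 °C; chromatography on Et3N-treated silica
Reagents that add atoms: tributyl(1-ethoxyvinyl)stannane, CCCC[Sn](CCCC)(CCCC)C(=C)OCC
Why: Twofold Stille coupling at the C3 bromides installs both acetyl groups in masked form, ring A and the benzyl ethers being inert to zerovalent palladium.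

Step 10
Reactants: 11 6,6'-{[2,4,6-tris(benzyloxy)-1,3-phenylene]bis(ethane-2,1-diyl)}bis[3-(1-ethoxyethenyl)-4-methoxy-5-methyl-2H-pyran-2-one]
Product: 14 2,4-bis(3-acetyl-2,6-dihydroxy-4-methoxy-5-methylbenzyl)-1,3,5-tris(benzyloxy)benzene, via ring-opened bis(keto ester) 12 (not isolated), via bis(ethoxyvinyl) bis(resorcinol) 13 (not isolated)
Conditions: NaOMe, MeOH–THF, 0 → 40 °C; evaporate; KN(SiMe3)2, THF, −78 → 50 °C; then 1 M HCl, THF, 0 °C → rt
Reagents that add atoms: water, O (acetyl oxygens, on hydrolysis of the enol ethers); sodium methoxide, C[O-].[Na+] (its methoxy groups are held only in 12 and leave again)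
Why: Proposed new method: methoxide adds to the lactone carbonyl C2 of each pyrone and opens it to the dienolate of keto ester 12, in which ester C1 and the ketone chain stay cis on the former ring double bond; the amide base then removes a proton from the ketone methylene C6 of the heptenoate (the former lateral CH2), this carbon attacks C1, methoxide leaves and the dienone tautomerises to the resorcinol dianion 13, whose enol ethers dilute acid hydrolyses to acetyl groups. The closest known reaction types are the base-induced recyclisation of 6-(2-oxoalkyl)-4-hydroxy-2-pyrones to acylphloroglucinols and the C6-to-C1 Claisen closure of 3,5-dioxohexanoate esters to phloroglucinol; new here is that the attacking methylene has no second activating group and that two rings are closed at once. Ring B and ring C each close by a 6-(enolendo)-exo-trig Claisen condensation that forms C1'–C2'. No stereocenter is formed. The step needs C-acylation of the ketone methylene by the ester in preference to any aldol path, and the substrate should secure it: the masked acetyl offers neither a second electrophilic carbonyl nor an acidic methyl, C5 is blocked by its methyl group, the 4-methoxy group prevents an unreactive oxido-pyrone and makes methoxide exchange degenerate, and re-lactonisation and double-bond isomerisation are reversible while aromatisation is not.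

Step 11
Reactants: 14 2,4-bis(3-acetyl-2,6-dihydroxy-4-methoxy-5-methylbenzyl)-1,3,5-tris(benzyloxy)benzene
Product: 15 2,4-bis(3-acetyl-2,6-dihydroxy-4-methoxy-5-methylbenzyl)benzene-1,3,5-triol
Conditions: H2 (1 atm), Pd/C, EtOAc–MeOH, rt; handled under argon and used directly
Reagents that add atoms: none
Why: Hydrogenolysis of the three benzyl aryl ethers; the ortho-hydroxy aryl ketones, the aryl methyl ethers and the diarylmethane bonds are not expected to be reduced at atmospheric pressure.

Step 12
Reactants: 16 (R)-2-methylbutanoic acid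
Product: 17 (R)-2-methylbutanoyl chloride
Conditions: (COCl)2, DMF (cat.), CH2Cl2, 0 °C → rt
Reagents that add atoms: oxalyl chloride, O=C(Cl)C(Cl)=O
Why: Acid chloride formation through the chloroiminium catalyst under base-free conditions, which gives no ketene and leaves the α-stereocentre untouched.

Step 13
Reactants: 15 2,4-bis(3-acetyl-2,6-dihydroxy-4-methoxy-5-methylbenzyl)benzene-1,3,5-triol; 17 (R)-2-methylbutanoyl chloride
Product: 18 (2R)-1-[3,5-bis(3-acetyl-2,6-dihydroxy-4-methoxy-5-methylbenzyl)-2,4,6-trihydroxyphenyl]-2-methylbutan-1-one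
Conditions: TiCl4, CH2Cl2–MeNO2, −20 → 0 °C; then 1 M HCl
Reagents that add atoms: none
Why: Friedel–Crafts acylation at C6 of ring A, the only unsubstituted aromatic carbon since rings B and C are hexasubstituted; the stereocentre comes from 17 and should be kept by working cold with a Lewis acid that spares the aryl methyl ethers.

Compound list
1 | 3-methylpentane-2,4-dione | CC(=O)C(C)C(C)=O | starting material
2 | 4-methyl-3,5-dioxohexanoic acid (C4 enolised, no defined configuration) | CC(=O)C(C)C(=O)CC(=O)O | intermediate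
3 | 4-hydroxy-5,6-dimethyl-2H-pyran-2-one | CC1=C(C)C(O)=CC(=O)O1 | intermediate
4 | 4-methoxy-5,6-dimethyl-2H-pyran-2-one | CC1=C(C)C(OC)=CC(=O)O1 | intermediate
5 | 3-bromo-4-methoxy-5,6-dimethyl-2H-pyran-2-one | CC1=C(C)C(OC)=C(Br)C(=O)O1 | intermediate
6 | phloroglucinol (benzene-1,3,5-triol) | Oc1cc(O)cc(O)c1 | starting material
7 | 2,4,6-trihydroxybenzene-1,3-dicarbaldehyde | O=Cc1c(O)cc(O)c(C=O)c1O | intermediate
8 | 2,4,6-tris(benzyloxy)benzene-1,3-dicarbaldehyde | O=Cc1c(OCc2ccccc2)cc(OCc2ccccc2)c(C=O)c1OCc1ccccc1 | intermediate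
9 | 6,6'-{[2,4,6-tris(benzyloxy)-1,3-phenylene]bis(2-hydroxyethane-2,1-diyl)}bis(3-bromo-4-methoxy-5-methyl-2H-pyran-2-one), mixture of diastereomers at the two carbinol carbons | c1ccccc1COc1cc(OCc2ccccc2)c(C(O)CC2=C(C)C(OC)=C(Br)C(=O)O2)c(OCc2ccccc2)c1C(O)CC1=C(C)C(OC)=C(Br)C(=O)O1 | intermediate
10 | 6,6'-{[2,4,6-tris(benzyloxy)-1,3-phenylene]bis(ethane-2,1-diyl)}bis(3-bromo-4-methoxy-5-methyl-2H-pyran-2-one) | c1ccccc1COc1cc(OCc2ccccc2)c(CCC2=C(C)C(OC)=C(Br)C(=O)O2)c(OCc2ccccc2)c1CCC1=C(C)C(OC)=C(Br)C(=O)O1 | intermediate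
11 | 6,6'-{[2,4,6-tris(benzyloxy)-1,3-phenylene]bis(ethane-2,1-diyl)}bis[3-(1-ethoxyethenyl)-4-methoxy-5-methyl-2H-pyran-2-one] (key-step precursor, acetyl groups masked) | c1ccccc1COc1cc(OCc2ccccc2)c(CCC2=C(C)C(OC)=C(C(=C)OCC)C(=O)O2)c(OCc2ccccc2)c1CCC1=C(C)C(OC)=C(C(=C)OCC)C(=O)O1 | intermediate
12 | dimethyl (2E,2'E)-7,7'-[2,4,6-tris(benzyloxy)-1,3-phenylene]bis[2-(1-ethoxyethenyl)-3-methoxy-4-methyl-5-oxohept-2-enoate], present as its bis(dienolate), C4 not configured | c1ccccc1COc1cc(OCc2ccccc2)c(CCC(=O)C(C)/C(OC)=C(/C(=C)OCC)C(=O)OC)c(OCc2ccccc2)c1CCC(=O)C(C)/C(OC)=C(/C(=C)OCC)C(=O)OC | intermediate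
13 | 2,2'-{[2,4,6-tris(benzyloxy)-1,3-phenylene]bis(methylene)}bis[4-(1-ethoxyethenyl)-5-methoxy-6-methylbenzene-1,3-diol] | c1ccccc1COc1cc(OCc2ccccc2)c(Cc2c(O)c(C)c(OC)c(C(=C)OCC)c2O)c(OCc2ccccc2)c1Cc1c(O)c(C)c(OC)c(C(=C)OCC)c1O | intermediate
14 | 2,4-bis(3-acetyl-2,6-dihydroxy-4-methoxy-5-methylbenzyl)-1,3,5-tris(benzyloxy)benzene | c1ccccc1COc1cc(OCc2ccccc2)c(Cc2c(O)c(C)c(OC)c(C(C)=O)c2O)c(OCc2ccccc2)c1Cc1c(O)c(C)c(OC)c(C(C)=O)c1O | intermediate
15 | 2,4-bis(3-acetyl-2,6-dihydroxy-4-methoxy-5-methylbenzyl)benzene-1,3,5-triol | Oc1cc(O)c(Cc2c(O)c(C)c(OC)c(C(C)=O)c2O)c(O)c1Cc1c(O)c(C)c(OC)c(C(C)=O)c1O | intermediate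
16 | (R)-2-methylbutanoic acid | CC[C@@H](C)C(=O)O | starting material
17 | (R)-2-methylbutanoyl chloride | CC[C@@H](C)C(=O)Cl | intermediate
18 | (2R)-1-[3,5-bis(3-acetyl-2,6-dihydroxy-4-methoxy-5-methylbenzyl)-2,4,6-trihydroxyphenyl]-2-methylbutan-1-one | CC[C@@H](C)C(=O)c1c(O)c(Cc2c(O)c(C)c(OC)c(C(C)=O)c2O)c(O)c(Cc2c(O)c(C)c(OC)c(C(C)=O)c2O)c1O | target

Total step count: 13. Longest linear sequence: 10 steps (steps 1, 2, 3, 4, 7, 8, 9, 10, 11, 13).

Steps most likely to fail

1. Step 10. The lactones may open and re-close without carbon–carbon bond formation, the open dianion may persist as an unreactive delocalised species, or only one arm may cyclise. Fallback by known chemistry, setting out from 6 (with 17) and returning at 18: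
   - Friedel–Crafts acylation of 6 with 17 (AlCl3, CH2Cl2–MeNO2, 0 °C) should give (R)-2-methyl-1-(2,4,6-trihydroxyphenyl)butan-1-one F1.
   - Friedel–Crafts acetylation of commercial 2-methylbenzene-1,3,5-triol (AcCl, AlCl3) should give 1-(2,4,6-trihydroxy-3-methylphenyl)ethan-1-one F2.
   - Protection of the 4- and 6-hydroxyls (MeOCH2Cl, iPr2NEt) should give 1-[2-hydroxy-4,6-bis(methoxymethoxy)-3-methylphenyl]ethan-1-one F3, the hydroxyl flanked by methyl and acetyl staying free; a regioisomer would be separated.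
   - Methylation (Me2SO4, K2CO3, acetone, reflux) should give 1-[2-methoxy-4,6-bis(methoxymethoxy)-3-methylphenyl]ethan-1-one F4.
   - HCl in MeOH should give 1-(4,6-dihydroxy-2-methoxy-3-methylphenyl)ethan-1-one F5.
   - Mannich reaction of F5 with dimethylmethylideneammonium iodide at its single free ring carbon should give 1-{3-[(dimethylamino)methyl]-2,4-dihydroxy-6-methoxy-5-methylphenyl}ethan-1-one F6.
   - Heating two equivalents of F6 with F1 in dioxane should alkylate both free positions of F1 through the ortho-quinone methide and give 18.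

2. Step 13. The α-stereocentre may erode by enolisation of the Lewis acid-bound ketone or acyl chloride, the methylene bridges may cleave or scramble under acid, and O-acylation may compete. Fallback, setting out from 14 and returning at 18:
   - 14 is acylated at the free carbon of ring A without a metal Lewis acid by the mixed anhydride of 16 and trifluoroacetic anhydride (CH2Cl2, 0 °C).
   - Phenolic esters formed on rings B and C are cleaved (K2CO3, MeOH, 0 °C) to give (R)-1-[3,5-bis(3-acetyl-2,6-dihydroxy-4-methoxy-5-methylbenzyl)-2,4,6-tris(benzyloxy)phenyl]-2-methylbutan-1-one F7.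
   - Hydrogenolysis (H2, Pd/C) then gives 18.

3. Step 7. The addition to the hindered, electron-rich dialdehyde may reverse (retro-aldol) on warming or stop after one arm. Fallback, setting out from 5 and 8 and returning at 10:
   - Condensation of 5 with 8 under Mg(OMe)2 in refluxing MeOH, made irreversible by dehydration, should give 6,6'-{[2,4,6-tris(benzyloxy)-1,3-phenylene]di[(E)-ethene-2,1-diyl]}bis(3-bromo-4-methoxy-5-methyl-2H-pyran-2-one) F8.
   - Diimide reduction of the two styryl double bonds (TsNHNH2, NaOAc, DME–H2O, reflux) spares the bromides, the benzyl ethers and the pyrone rings and gives 10.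

Further compounds
F1 | step 10 | (R)-2-methyl-1-(2,4,6-trihydroxyphenyl)butan-1-one | CC[C@@H](C)C(=O)c1c(O)cc(O)cc1O
F2 | step 10 | 1-(2,4,6-trihydroxy-3-methylphenyl)ethan-1-one | CC(=O)c1c(O)cc(O)c(C)c1O
F3 | step 10 | 1-[2-hydroxy-4,6-bis(methoxymethoxy)-3-methylphenyl]ethan-1-one | CC(=O)c1c(OCOC)cc(OCOC)c(C)c1O
F4 | step 10 | 1-[2-methoxy-4,6-bis(methoxymethoxy)-3-methylphenyl]ethan-1-one | CC(=O)c1c(OCOC)cc(OCOC)c(C)c1OC
F5 | step 10 | 1-(4,6-dihydroxy-2-methoxy-3-methylphenyl)ethan-1-one | CC(=O)c1c(O)cc(O)c(C)c1OC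
F6 | step 10 | 1-{3-[(dimethylamino)methyl]-2,4-dihydroxy-6-methoxy-5-methylphenyl}ethan-1-one | CC(=O)c1c(O)c(CN(C)C)c(O)c(C)c1OC
F7 | step 13 | (R)-1-[3,5-bis(3-acetyl-2,6-dihydroxy-4-methoxy-5-methylbenzyl)-2,4,6-tris(benzyloxy)phenyl]-2-methylbutan-1-one | CC[C@@H](C)C(=O)c1c(OCc2ccccc2)c(Cc2c(O)c(C)c(OC)c(C(C)=O)c2O)c(OCc2ccccc2)c(Cc2c(O)c(C)c(OC)c(C(C)=O)c2O)c1OCc1ccccc1
F8 | step 7 | 6,6'-{[2,4,6-tris(benzyloxy)-1,3-phenylene]di[(E)-ethene-2,1-diyl]}bis(3-bromo-4-methoxy-5-methyl-2H-pyran-2-one) | c1ccccc1COc1cc(OCc2ccccc2)c(/C=C/C2=C(C)C(OC)=C(Br)C(=O)O2)c(OCc2ccccc2)c1/C=C/C1=C(C)C(OC)=C(Br)C(=O)O1
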